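Follow the electrophile. At 0.087 M it is the limiting reagent in east, south-west and north-west, so its books answer the question.

| flask | electrophile | nucleophile | solid base | remark | time |
|---|---|---|---|---|---|
| Sunday's | 0.087 M | 0.073 M | 0.261 M | run made earlier |  |
| Friday's | 0.087 M | 0.15 M | 0.261 M | run made earlier |  |
| Saturday's | 0.087 M | 0.16 M | 0.261 M | run made earlier |  |
| east | 0.087 M | 0.0960 M | 0.261 M |  | 25 min |
| south-west | 0.087 M | 0.140 M | 0.261 M |  | 25 min |
| north-west | 0.087 M | 0.220 M | 0.261 M |  | 25 min |

| run | time / min | electrophile / % | product / % |
|---|---|---|---|
| Sunday's | 4.00 | 98 | 2 |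
| Sunday's | 8.00 | 94 | 5 |
| Sunday's | 10.0 | 95 | 7 |
| Sunday's | 15.0 | 90 | 8 |
| Sunday's | 20.0 | 87 | 12 |
| Friday's | 4.00 | 95 | 8 |
| Friday's | 8.00 | 86 | 10 |
| Friday's | 10.0 | 84 | 15 |
| Friday's | 15.0 | 79 | 16 |
| Friday's | 20.0 | 77 | 24 |
| Saturday's | 4.00 | 92 | 6 |
| Saturday's | 8.00 | 84 | 10 |
| Saturday's | 10.0 | 84 | 14 |
| Saturday's | 15.0 | 78 | 23 |
| Saturday's | 20.0 | 75 | 28 |

(readings scatter by 1.5 percentage points)

- as a solid, counted per litre of solution: solid base
- what was read earlier has a scatter of 1.5 percentage points, one standard deviation
- steps that have been proposed: solid base <-> free base; electrophile + nucleophile -> acid set free + product; acid set free + free base <-> salt of the base; nucleophile + acid set free <-> protonated nucleophile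
- at the start none of the solid base is in solution

- part of the electrophile that has reacted at the end, east
- part of the electrophile that has reacted at the end, south-west
- part of the electrophile that has reacted at the end, north-west
- what raising the concentration of nucleophile from its lowest to its highest value here does to the part of the electrophile that has reacted (changes below 5 percentage points count as none) (it falls / it rises / no change)

The ledger opens with the charge, booked as one whole. The first entry is electrophile still there, the second is product. In Saturday's run at 20.0 min they read 75 % and 28 %, together 103 %. With a scatter of 1.5 percentage points on each reading, that closes, and I open no third entry. Each mole booked to product also takes a mole of nucleophile and sets a mole of acid free, and that acid can hold further nucleophile as protonated nucleophile. I don't book this separately; I reckon on the nucleophile as charged, N, and let the constant carry the loss.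

With f the fraction of electrophile left after time t, I work in logarithms:

ln f = −k N t

Saturday's run gives

k = −ln(75 %) / (0.16 M × 20.0 min) = 0.0899 L mol⁻¹ min⁻¹

This k, the fall in ln f per minute and per mole of nucleophile charged per litre, is a reading. Sunday's last reading, at 0.073 M, gives 0.0954 L mol⁻¹ min⁻¹.

At 25 min, my reacted share 1 − f is:

east: 19.4 %
south-west: 27.0 %
north-west: 39.0 %

The forecast says 19 %, 27 % and 37 %; from lowest to highest nucleophile, it rises, and “Conversion clearly rises with nucleophile”. We agree on east and south-west; for north-west my figure is higher.

The flasks give 19.7 %, 27.4 % and 39.6 %: from lowest to highest nucleophile, it rises, by 20 points.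

    solid base ⇌ free base, rate k1*(cs1 - [free base]) while solid is left; crystals form when [free base] > cs1 (solubility = 33.0 mM, k = 0.0190 min⁻¹)
    electrophile + nucleophile → acid set free + product (k = 0.110 L mol⁻¹ min⁻¹)
    acid set free + free base ⇌ salt of the base, settled at all times (K = 2.50 × 10⁵ L mol⁻¹)
    nucleophile + acid set free ⇌ protonated nucleophile, settled at all times (K = 44000 L mol⁻¹)

The gap between north-west and east comes from the difference in nucleophile. North-west stands at 39.6 %, and the same flask with the difference in nucleophile taken away, its charge lowered to east's, gives 19.7 %; k on that charge gives 19.4 %. The same k can go further on south-west. Read at 1.0 h, it predicts 53.0 % reacted. That flask has 47.8 % reacted, with free nucleophile down to 54 % of its charge.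

(The runs were generated by integration with made-up constants, noise included.)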